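**Analysis of the target**

Cladonaphchrom B (22) is a 2-methylchroman whose C4 carries a 4,5-dimethoxynaphthalen-1-yl group. The chroman is numbered O1, C2–C4, C4a, C5–C8, C8a (ring A is its benzene ring, ring B the dihydropyran), and the naphthalene carries primed locants, so C4 is bonded to C4' and the methoxy groups sit on the peri carbons C1' and C8'. There are two stereocentres, C2 (S, methyl) and C4 (S, aryl); they are 1,3-related across ring B and cis. The C4–H bond is doubly benzylic and flanked by two electron-rich arenes, so C4 can ionise or be oxidised; the free C5 phenol and the 1,8-dioxygenated naphthalene are also oxidation-prone. The synthesis is hard for three reasons: the C4–C4' bond lies between the C5 oxygen and the peri C5'–H, which crowds any union of two finished halves; three aryl oxygens must be told apart (two methyl ethers, one free hydroxyl); and absolute configuration has to be created and then relayed from one centre to the other. The strategy rests on the substituted naphthalene ring (C1'–C4', C4a', C8a'): its oxygen on C1' is para to the chromanyl group on C4', and the second oxygen sits on the neighbouring peri carbon C8'. C1'–C2'–C3'–C4' with the C1' oxygen is therefore the skeleton of a 2-substituted furan, and C4a'–C8a' with C8' is a 3-substituted benzyne, so the naphthalene can be grown on a furan already attached to C4.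

**Retrosynthetic reasoning**

22 ⇒ 21. The C5 hydroxyl is the only oxygen that must end free, so it is carried as a benzyl ether and the O–CH2Ph bond is cut last. Benzyl is chosen because it has to pass organolithium, Grignard, strong-acid and basic oxidative steps, and because its removal by hydrogenolysis is neutral and cannot ionise C4. The forward step only has to leave the naphthalene and the C4–H bond alone.

21 ⇒ 20. Both O–CH3 bonds are cut together. Revealing the two naphthalene oxygens as free hydroxyls at the same stage lets one alkylation install both methyl groups, while the benzyl group keeps the third oxygen distinct. The forward reaction has to methylate a phenol that is held in a peri hydrogen bond.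

20 ⇒ 18 (through 19). The C8'–O bond is traced back to a C8'–B bond, and the aromatic C1'–C4' ring to its oxygen-bridged isomer 18, in which the C1' oxygen is still also bonded to C4'. In the forward direction the bridge is opened first (18 → 19), while C8' still carries boron. Heterolysis of a bridge C–O bond puts positive charge on C4' or on C1'; C4' is tertiary and the acceptor on C8' gives no help to charge on C1', so C4'–O breaks and C1' keeps the oxygen and loses its proton. If boron were oxidised first, a hydroxyl on C8' would stabilise charge on C1' and could divert the cleavage to C1'–O; no naphthol with the chromanyl group on C4' can form that way, because C4' has no hydrogen to lose. Oxidation of the C–B bond then gives 20.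

18 ⇒ 11 + 15 (through 16 and 17). This is the central cut: C4'–C4a' and C1'–C8a' are broken, which returns the furan 11 and the aryne 17. The cut is placed here and not at C4–C4' because it takes the whole naphthalene away from the crowded C4 centre and leaves only a small furan there. It also solves the placement of the peri oxygens, since the boron substituent of 17 decides which way round the two partners combine. The triflate 15 is the bench-stable source of 17 by halogen–magnesium exchange (16) and loss of triflate. The forward reaction has to deliver the chromanyl group distal to boron; no lasting stereocentre is made.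

11 ⇒ 10 ⇒ 6 + 7 (through 8 and 9). The C4–H bond is cut first (ionic reduction of the tertiary carbinol 10), then the C4–furyl bond (addition of metalated furan 8/9 to ketone 6). This order makes C4 a planar cation at the moment its configuration is decided, so the existing C2 centre can direct the hydride to give the cis isomer. Ketone 6 is the natural electrophile because its carbonyl carbon is C4.

6 ⇒ 4 (through 5) ⇒ 3 ⇒ 1 (through 2). The C2–H bond is cut by an asymmetric conjugate reduction of chromone 4, the only event that creates absolute configuration. Chromone 4 is the benzyl ether of 3, and the pyranone ring of 3 comes from 1 by Claisen condensation with an acetate ester to diketone 2 and cyclodehydration. Starting from 1 fixes the C5 oxygen pattern from the outset, and its two phenols are equivalent, so ring closure is unambiguous.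

15 ⇒ 14 ⇒ 12 (through 13). The S–O bond of the triflate and the C–B bond are cut in turn. One of the two equivalent bromines of 12 is exchanged for lithium (13) and replaced by boron; the other stays as the handle for aryne generation.

**Alternatives that were turned down**

Alternative 1: The disconnection is C3–C4 and O1–C2 of ring B, with ring A and the naphthalene already joined at C4 in the diaryl carbinol A2.
- Forward key step: acid dehydrates A2 to the ortho-quinone methide A3, which adds the enol ether 2-methoxypropene A4 in an inverse-demand hetero-Diels–Alder reaction. The product is the mixed ketal A1, whose C2 would then be reduced through the oxocarbenium ion with a hydrosilane.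
- For: it is the shortest of all the routes and highly convergent. The symmetric resorcinol core needs no protecting group and either hydroxyl can close the ring. Axial hydride delivery to the C2 oxocarbenium ion should give the cis isomer.
- Against: C4 is made from a planar, achiral quinone methide, so a single configuration at C4 in A1 depends wholly on an external chiral acid distinguishing the faces of a hindered methide. A4 is hydrolysed and oligomerised by the acid that generates A3. The later ketal reduction again exposes the doubly benzylic C4, now next to a free phenol, to conditions under which it can revert to A3 and lose its configuration.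
- Comparison: on step count and convergence this alternative is stronger. The chosen route offers instead an absolute configuration set at C2 by a conjugate reduction and passed to C4 by the substrate, with no stereocentre resting on face selection at a free quinone methide.

Alternative 2: The disconnection is C2–C3 and C4–C4a of ring B, giving the aryl vinyl ether A6 and the vinylnaphthalene A7.
- Forward key step: protonation of A6 at its terminal carbon gives an O-aryl oxocarbenium ion, which the alkene of A7 attacks. The resulting C4 cation, benzylic to the naphthalene, closes on ring A in a Friedel–Crafts step to give the chroman A5. The chlorines and the benzyl group are then removed by hydrogenolysis.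
- For: both ring carbon–carbon bonds form in one operation from two simple pieces, and a chair-like closure should favour the cis relationship.
- Against: ring closure has to occur at the carbon of ring A between the two oxygen substituents, the most hindered site. That is why A6 carries chlorine blockers at the future C6 and C8; they deactivate the ring for the Friedel–Crafts step and cost steps to introduce and remove. A7 is an electron-rich styrene that oligomerises under acid, and the oxocarbenium ion has only an aryl ether to stabilise it. Nothing in either partner controls absolute configuration.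
- Comparison: convergence is equal or better. The chosen route offers in its place enantiocontrol, an oxygen pattern on ring A that is inherited from 1 without blocking groups, and a ring closure (the cycloaddition) that does not depend on electrophilic substitution at a hindered arene carbon.

Alternative 3: The disconnection is the C3=C4 bond of the 2H-chromene A8, which leads back to the diene A9 with C2 taken from a chiral secondary allylic ether.
- Forward key step: ring-closing metathesis of A9 joins the allyl ether alkene to the 1,1-diarylethene and gives A8. Hydrogenation from the face opposite the methyl group would then set C4 and could remove the benzyl group in the same operation.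
- For: the C2 configuration comes from the chiral pool and is independent of any catalyst, which is more certain than the chosen route on absolute configuration. The endgame is short.
- Against: the metathesis must engage a 1,1-disubstituted alkene whose two aryl groups are a 1-naphthyl and a 2,6-dioxygenated phenyl, a very hindered partner that closes slowly to a trisubstituted alkene. Building A9 needs the crowded diaryl ketone, its methylenation and an aryl ether formation at a secondary allylic carbon, where allylic transposition or ionisation would erode the configuration. The facial bias of a remote methyl on a nearly flat chromene is modest.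
- Comparison: this alternative is shorter and its absolute configuration is more secure. The chosen route offers in its place a C4 junction that is built while the aryl group is still a small furan, and a C4 configuration fixed by hydride delivery to a cation and not by a hydrogenation of uncertain facial bias.

Key step: step 8

Assumption: the (R) antipode of the bisphosphine is written for step 3; the facial sense with chromone 4 is to be confirmed on the first run, and the mirror-image ligand is used if the (2R)-ketone results.

**Route**

Step 1
Reactants: 1 2',6'-dihydroxyacetophenone
Product: 3 5-hydroxy-2-methyl-4H-chromen-4-one, via 1,3-diketone 2 (not isolated)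
Conditions: NaH, EtOAc, THF, reflux; then conc. HCl, AcOH, 80 °C
Reagents that add atoms: ethyl acetate, CCOC(C)=O
Why: Crossed Claisen condensation of the ketone enolate (both phenols masked as phenoxides) with the ester gives the 1,3-diketone; acid then closes the pyranone by attack of a phenol on the distal carbonyl and loss of water (cyclodehydration), and because the two phenols are equivalent only one chromone can form.

Step 2
Reactants: 3 5-hydroxy-2-methyl-4H-chromen-4-one
Product: 4 5-(benzyloxy)-2-methyl-4H-chromen-4-one
Conditions: BnBr, K2CO3, DMF, 70 °C
Reagents that add atoms: benzyl bromide, BrCc1ccccc1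
Why: Williamson ether synthesis; the C5 hydroxyl is hydrogen-bonded to the C4 carbonyl and therefore needs a polar solvent and warming, but it is the only acidic site.

Step 3
Reactants: 4 5-(benzyloxy)-2-methyl-4H-chromen-4-one
Product: 6 (2S)-5-(benzyloxy)-2-methylchroman-4-one, via silyl enol ether 5 (not isolated)
Conditions: Cu(OAc)2 (cat.), (R)-DTBM-SEGPHOS (cat.), (EtO)2MeSiH, toluene, 0 °C; then 1 M HCl, THF, 0 °C
Reagents that add atoms: none
Why: Asymmetric conjugate reduction of a chromone by a bisphosphine-ligated CuH: hydride is delivered to C2 from the face chosen by the ligand, which sets C2 as S; the copper enolate is silylated by the silane, which turns the catalyst over and keeps the ketone masked from 1,2-reduction and from ring opening by β-elimination until the mild acidic work-up.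

Step 4
Reactants: 6 (2S)-5-(benzyloxy)-2-methylchroman-4-one; 7 furan
Product: 10 (2S)-5-(benzyloxy)-4-(furan-2-yl)-2-methylchroman-4-ol (both C4 epimers), via 2-furyllithium 8 (not isolated), via 2-furylcerium dichloride 9 (not isolated)
Conditions: n-BuLi, THF, 0 °C; CeCl3, −78 °C; then 6, −78 °C; aq NH4Cl
Reagents that add atoms: none
Why: α-Lithiation of furan and transmetalation to cerium give a compact, weakly basic nucleophile for 1,2-addition to a hindered, donor-deactivated and enolisable ketone; avoiding the enolate protects C2 from racemisation by reversible retro-oxa-Michael ring opening, and the configuration of the new carbinol centre is irrelevant because it is ionised in step 5.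

Step 5
Reactants: 10 (2S)-5-(benzyloxy)-4-(furan-2-yl)-2-methylchroman-4-ol
Product: 11 (2S,4R)-5-(benzyloxy)-4-(furan-2-yl)-2-methylchroman (2,4-cis)
Conditions: Et3SiH, TFA, CH2Cl2, −40 → 0 °C
Reagents that add atoms: none
Why: Ionic hydrogenation: acid ionises the tertiary carbinol to a cation stabilised by the furan and by the two ortho oxygens of ring A, and the silane delivers hydride pseudo-axially to the half-chair that holds the C2 methyl pseudo-equatorial, that is on the face of the axial C2–H, so the furyl group ends cis to the methyl group (4R); excess silane at low temperature should outrun acid-induced reactions of the furan.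

Step 6
Reactants: 12 2,6-dibromophenol
Product: 14 2-bromo-6-(4,4,5,5-tetramethyl-1,3,2-dioxaborolan-2-yl)phenol, via dilithiated phenoxide 13 (not isolated)
Conditions: n-BuLi (2.1 equiv), THF, −78 °C; iPrOBpin, −78 °C → rt; aq NH4Cl
Reagents that add atoms: 2-isopropoxy-4,4,5,5-tetramethyl-1,3,2-dioxaborolane, CC(C)OB1OC(C)(C)C(C)(C)O1
Why: The first equivalent of base forms the phenoxide and the second effects a single bromine–lithium exchange ortho to the oxygen (the dianion resists a second exchange); electrophilic borylation of the aryllithium and acidification give the pinacol boronate.

Step 7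
Reactants: 14 2-bromo-6-(4,4,5,5-tetramethyl-1,3,2-dioxaborolan-2-yl)phenol
Product: 15 2-bromo-6-(4,4,5,5-tetramethyl-1,3,2-dioxaborolan-2-yl)phenyl trifluoromethanesulfonate
Conditions: Tf2O, pyridine, CH2Cl2, 0 °C
Reagents that add atoms: trifluoromethanesulfonic anhydride, O=S(=O)(OS(=O)(=O)C(F)(F)F)C(F)(F)F
Why: O-Sulfonylation of the phenol; pyridine takes up the acid, and the boronate and the bromide are inert.

Step 8
Reactants: 11 (2S,4R)-5-(benzyloxy)-4-(furan-2-yl)-2-methylchroman; 15 2-bromo-6-(4,4,5,5-tetramethyl-1,3,2-dioxaborolan-2-yl)phenyl trifluoromethanesulfonate
Product: 18 1,4-epoxy-1,4-dihydronaphthalene cycloadduct (chromanyl on bridgehead C4'; Bpin on C8'; both bridgehead diastereomers), via arylmagnesium chloride 16 (not isolated), via 3-borylbenzyne 17 (not isolated)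
Conditions: iPrMgCl·LiCl (slow addition to 11 and excess 15), THF, −40 °C → rt
Reagents that add atoms: none
Why: Bromine–magnesium exchange at the carbon ortho to the triflate, which activates it, gives arylmagnesium 16, and loss of chloromagnesium triflate gives aryne 17, which the furan ring of 11 traps in a concerted but asynchronous [4+2] cycloaddition; this is the known aryne–furan Diels–Alder reaction of 3-borylbenzynes with 2-substituted furans. The new six-membered carbocycle is closed intermolecularly by suprafacial addition across furan C2 and C5, which become the bridgeheads C4' and C1' of a 7-oxabicyclo[2.2.1]heptadiene as the C4'–C4a' and C1'–C8a' bonds form. The step needs regioselectivity: the boryl group makes the neighbouring aryne carbon the more electrophilic terminus and also shields it, so the unsubstituted, more nucleophilic furan C5 bonds there and the carbon bearing the bulky chroman-4-yl group bonds to the remote terminus, which places the chromanyl group distal to boron. The two bridgehead stereocentres arise together (the bridge enforces their cis relation) and are not controlled by the distant chroman centres, so both diastereomers are expected; this does no harm because both centres become sp2 in step 9. Slow addition of the Grignard reagent to a mixture of both partners lets the aryne meet the furan and not unreacted organometallic, and the benzyl ether, the boronate and the C2 and C4 stereocentres are inert under these conditions.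

Step 9
Reactants: 18 1,4-epoxy-1,4-dihydronaphthalene cycloadduct
Product: 20 4-[(2S,4S)-5-(benzyloxy)-2-methylchroman-4-yl]naphthalene-1,8-diol, via 8-boryl-1-naphthol 19 (not isolated)
Conditions: TFA, CH2Cl2, 0 °C; evaporate; NaBO3·4H2O, degassed THF/H2O, rt
Reagents that add atoms: sodium perborate tetrahydrate NaBO3·4H2O, [Na+].[Na+].O[B-]1(O)OO[B-](O)(O)OO1
Why: Acid-induced isomerisation of a 1,4-epoxy-1,4-dihydronaphthalene to a 1-naphthol: protonation of the bridge oxygen and heterolysis of the tertiary, allylic and benzylic C4'–O bond (the boryl group on C8' gives no support to charge on C1') is followed by loss of the C1' proton, so the oxygen stays on C1' and both bridgehead diastereomers converge; perborate then turns C8'–B into C8'–OH by migration of the aryl group from boron to oxygen, and the chroman centres are not involved.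

Step 10
Reactants: 20 4-[(2S,4S)-5-(benzyloxy)-2-methylchroman-4-yl]naphthalene-1,8-diol
Product: 21 (2S,4S)-5-(benzyloxy)-4-(4,5-dimethoxynaphthalen-1-yl)-2-methylchroman
Conditions: MeI (excess), Cs2CO3, DMF, 40 °C, under argon
Reagents that add atoms: iodomethane, CI
Why: Double Williamson methylation; Cs2CO3 in DMF with excess alkylating agent is chosen because the second phenol is held in a peri hydrogen bond to the first methoxy oxygen, and the benzyl ether keeps the C5 oxygen out of play.

Step 11
Reactants: 21 (2S,4S)-5-(benzyloxy)-4-(4,5-dimethoxynaphthalen-1-yl)-2-methylchroman
Product: 22 cladonaphchrom B, (2S,4S)-4-(4,5-dimethoxynaphthalen-1-yl)-2-methylchroman-5-ol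
Conditions: H2 (1 atm), Pd/C, EtOAc/MeOH, rt
Reagents that add atoms: none
Why: Hydrogenolysis of the benzyl aryl ether under neutral conditions; C4 bears no heteroatom and is not cleaved, and the naphthalene is not reduced at ambient pressure and temperature.

**Compound list**

1 | 2',6'-dihydroxyacetophenone | CC(=O)c1c(O)cccc1O | starting material
2 | 1-(2,6-dihydroxyphenyl)butane-1,3-dione (not isolated) | CC(=O)CC(=O)c1c(O)cccc1O | intermediate
3 | 5-hydroxy-2-methyl-4H-chromen-4-one | CC1=CC(=O)c2c(O)cccc2O1 | intermediate
4 | 5-(benzyloxy)-2-methyl-4H-chromen-4-one | CC1=CC(=O)c2c(OCc3ccccc3)cccc2O1 | intermediate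
5 | (2S)-5-(benzyloxy)-4-{[diethoxy(methyl)silyl]oxy}-2-methyl-2H-chromene (not isolated) | C[C@H]1C=C(O[Si](C)(OCC)OCC)c2c(OCc3ccccc3)cccc2O1 | intermediate
6 | (2S)-5-(benzyloxy)-2-methylchroman-4-one | C[C@H]1CC(=O)c2c(OCc3ccccc3)cccc2O1 | intermediate
7 | furan | c1ccoc1 | starting material
8 | 2-furyllithium (not isolated) | [Li]c1ccco1 | intermediate
9 | 2-furylcerium dichloride (not isolated) | Cl[Ce](Cl)c1ccco1 | intermediate
10 | (2S)-5-(benzyloxy)-4-(furan-2-yl)-2-methylchroman-4-ol, both C4 epimers | C[C@H]1CC(O)(c2ccco2)c2c(OCc3ccccc3)cccc2O1 | intermediate
11 | (2S,4R)-5-(benzyloxy)-4-(furan-2-yl)-2-methylchroman (2,4-cis) | C[C@H]1C[C@@H](c2ccco2)c2c(OCc3ccccc3)cccc2O1 | intermediate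
12 | 2,6-dibromophenol | Oc1c(Br)cccc1Br | starting material
13 | lithium 2-bromo-6-lithiophenoxide (not isolated) | [Li]Oc1c(Br)cccc1[Li] | intermediate
14 | 2-bromo-6-(4,4,5,5-tetramethyl-1,3,2-dioxaborolan-2-yl)phenol | CC1(C)OB(OC1(C)C)c1cccc(Br)c1O | intermediate
15 | 2-bromo-6-(4,4,5,5-tetramethyl-1,3,2-dioxaborolan-2-yl)phenyl trifluoromethanesulfonate | CC1(C)OB(OC1(C)C)c1cccc(Br)c1OS(=O)(=O)C(F)(F)F | intermediate
16 | 2-(chloromagnesio)-6-(4,4,5,5-tetramethyl-1,3,2-dioxaborolan-2-yl)phenyl trifluoromethanesulfonate (not isolated) | CC1(C)OB(OC1(C)C)c1cccc([Mg]Cl)c1OS(=O)(=O)C(F)(F)F | intermediate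
17 | 3-(4,4,5,5-tetramethyl-1,3,2-dioxaborolan-2-yl)benzyne (not isolated) | CC1(C)OB(OC1(C)C)C1=CC=CC#C1 | intermediate
18 | (2S,4R)-5-(benzyloxy)-2-methyl-4-[5-(4,4,5,5-tetramethyl-1,3,2-dioxaborolan-2-yl)-1,4-dihydro-1,4-epoxynaphthalen-1-yl]chroman (chromanyl on bridgehead C4', boron on C8'; both bridgehead diastereomers) | C[C@H]1C[C@@H](C23C=CC(O2)c2c(B4OC(C)(C)C(C)(C)O4)cccc23)c2c(OCc3ccccc3)cccc2O1 | intermediate
19 | 4-[(2S,4S)-5-(benzyloxy)-2-methylchroman-4-yl]-8-(4,4,5,5-tetramethyl-1,3,2-dioxaborolan-2-yl)naphthalen-1-ol (not isolated) | C[C@H]1C[C@@H](c2ccc(O)c3c(B4OC(C)(C)C(C)(C)O4)cccc23)c2c(OCc3ccccc3)cccc2O1 | intermediate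
20 | 4-[(2S,4S)-5-(benzyloxy)-2-methylchroman-4-yl]naphthalene-1,8-diol | C[C@H]1C[C@@H](c2ccc(O)c3c(O)cccc23)c2c(OCc3ccccc3)cccc2O1 | intermediate
21 | (2S,4S)-5-(benzyloxy)-4-(4,5-dimethoxynaphthalen-1-yl)-2-methylchroman | C[C@H]1C[C@@H](c2ccc(OC)c3c(OC)cccc23)c2c(OCc3ccccc3)cccc2O1 | intermediate
22 | cladonaphchrom B, (2S,4S)-4-(4,5-dimethoxynaphthalen-1-yl)-2-methylchroman-5-ol | C[C@H]1C[C@@H](c2ccc(OC)c3c(OC)cccc23)c2c(O)cccc2O1 | target

The C4 descriptor changes from R (11, 18) to S (19–22) only because the priority of the aryl group changes; the spatial arrangement is the same throughout.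

**Step count and risk**

Total: 11 steps. Longest linear sequence: 9 steps (steps 1–5 and 8–11); the aryne precursor 15 is made in 2 steps (6 and 7) and joins at step 8.

Step 8 (key step). The most likely failure is slow bromine–magnesium exchange relative to the other reactions open to the Grignard reagent (addition to the aryne already formed, attack on boron or on the sulfonyl group). The aryne would then be consumed by organometallic species and not by the furan, which is the limiting and more valuable partner. A second possibility is erosion of the distal selectivity. The fallback joins a finished naphthalene to C4 instead of building it; it sets out from 6 and returns at 21. 1,8-Dimethoxynaphthalene F1 is brominated para to a methoxy group (NBS, MeCN) to give 4-bromo-1,8-dimethoxynaphthalene F2. Bromine–lithium exchange (n-BuLi, THF, −78 °C) gives (4,5-dimethoxynaphthalen-1-yl)lithium F3, which is added to ketone 6 (CeCl3 as additive, −78 °C) to give (2S)-5-(benzyloxy)-4-(4,5-dimethoxynaphthalen-1-yl)-2-methylchroman-4-ol F4. Ionic hydrogenation (Et3SiH, TFA, CH2Cl2) as in step 5 then gives 21.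

Step 9. Two things may go wrong. In the cationic opening, a 1,2-hydride shift from chroman C4 to the C4' cation would scramble C4, or the other bridge bond could cleave. In the second half, the electron-rich naphthol and the peri-diol may be over-oxidised by the basic peroxide or by air. The fallback avoids any free 1,8-diol and any free naphthol in the presence of oxidant; it sets out from 18 and returns at 21. After the acid step, 19 is isolated and its naphthol is methylated (MeI, Cs2CO3, DMF) to give (2S,4S)-5-(benzyloxy)-4-[4-methoxy-5-(4,4,5,5-tetramethyl-1,3,2-dioxaborolan-2-yl)naphthalen-1-yl]-2-methylchroman F5. The boronate is then oxidised (NaBO3·4H2O, THF/H2O) to the hydrogen-bonded 5-[(2S,4S)-5-(benzyloxy)-2-methylchroman-4-yl]-8-methoxynaphthalen-1-ol F6, and a second methylation gives 21. Loss of configuration at C4 in the opening itself would be answered by the fallback described for step 8.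

Step 5. The risks are poor facial selectivity in the hydride delivery (the peri benzyloxy group may distort the half-chair) and acid-induced reactions of the furan (ring opening, or capture of the cation by a second furan). The fallback sets C4 by alkene hydrogenation under steric approach control; it sets out from 10 and returns at 11. Dehydration (TsOH cat., toluene, 50 °C) gives (2S)-5-(benzyloxy)-4-(furan-2-yl)-2-methyl-2H-chromene F7. Homogeneous hydrogenation with [Ir(cod)(PCy3)(py)]PF6 (H2, CH2Cl2) should add hydrogen to the face opposite the C2 methyl and spare the furan and the benzyl ether, which gives 11.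

Step 3. The risks are insufficient enantioselectivity or slow hydride transfer to C2, since chromone 4 is a vinylogous ester further deactivated by the C5 oxygen, and partial racemisation through ring opening of the enolate. The fallback creates C2 by forming the C2–CH3 bond and not the C2–H bond; it sets out from 1 and returns at 6. Formylation of 1 with ethyl formate and NaH followed by acid cyclodehydration (as in step 1) gives 5-hydroxy-4H-chromen-4-one F8, and benzylation (BnBr, K2CO3, DMF) gives 5-(benzyloxy)-4H-chromen-4-one F9. Copper-catalysed asymmetric conjugate addition of MeMgBr (CuBr·SMe2, a chiral ferrocenyl diphosphine of the Josiphos family, low temperature; ligand antipode chosen for the S product) then gives 6.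

**Further compounds**

F1 | step 8 | 1,8-dimethoxynaphthalene | COc1cccc2cccc(OC)c12
F2 | step 8 | 4-bromo-1,8-dimethoxynaphthalene | COc1ccc(Br)c2cccc(OC)c12
F3 | step 8 | (4,5-dimethoxynaphthalen-1-yl)lithium | [Li]c1ccc(OC)c2c(OC)cccc12
F4 | step 8 | (2S)-5-(benzyloxy)-4-(4,5-dimethoxynaphthalen-1-yl)-2-methylchroman-4-ol, both C4 epimers | C[C@H]1CC(O)(c2ccc(OC)c3c(OC)cccc23)c2c(OCc3ccccc3)cccc2O1
F5 | step 9 | (2S,4S)-5-(benzyloxy)-4-[4-methoxy-5-(4,4,5,5-tetramethyl-1,3,2-dioxaborolan-2-yl)naphthalen-1-yl]-2-methylchroman | C[C@H]1C[C@@H](c2ccc(OC)c3c(B4OC(C)(C)C(C)(C)O4)cccc23)c2c(OCc3ccccc3)cccc2O1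
F6 | step 9 | 5-[(2S,4S)-5-(benzyloxy)-2-methylchroman-4-yl]-8-methoxynaphthalen-1-ol | C[C@H]1C[C@@H](c2ccc(OC)c3c(O)cccc23)c2c(OCc3ccccc3)cccc2O1
F7 | step 5 | (2S)-5-(benzyloxy)-4-(furan-2-yl)-2-methyl-2H-chromene | C[C@H]1C=C(c2ccco2)c2c(OCc3ccccc3)cccc2O1
F8 | step 3 | 5-hydroxy-4H-chromen-4-one | O=C1C=COc2cccc(O)c12
F9 | step 3 | 5-(benzyloxy)-4H-chromen-4-one | O=C1C=COc2cccc(OCc3ccccc3)c12
A1 | alternative 1 | (4S)-4-(4,5-dimethoxynaphthalen-1-yl)-2-methoxy-2-methylchroman-5-ol, both C2 epimers | COC1(C)C[C@@H](c2ccc(OC)c3c(OC)cccc23)c2c(O)cccc2O1
A2 | alternative 1 | 2-[(4,5-dimethoxynaphthalen-1-yl)(hydroxy)methyl]benzene-1,3-diol | OC(c1ccc(OC)c2c(OC)cccc12)c1c(O)cccc1O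
A3 | alternative 1 | 6-[(4,5-dimethoxynaphthalen-1-yl)methylidene]-5-hydroxycyclohexa-2,4-dien-1-one (ortho-quinone methide) | O=C1C=CC=C(O)C1=Cc1ccc(OC)c2c(OC)cccc12
A4 | alternative 1 | 2-methoxypropene | COC(C)=C
A5 | alternative 2 | (2S,4S)-5-(benzyloxy)-6,8-dichloro-4-(4,5-dimethoxynaphthalen-1-yl)-2-methylchroman (2,4-cis) | C[C@H]1C[C@@H](c2ccc(OC)c3c(OC)cccc23)c2c(OCc3ccccc3)c(Cl)cc(Cl)c2O1
A6 | alternative 2 | 1-(benzyloxy)-2,4-dichloro-5-(ethenyloxy)benzene | C=COc1cc(OCc2ccccc2)c(Cl)cc1Cl
A7 | alternative 2 | 4-ethenyl-1,8-dimethoxynaphthalene | C=Cc1ccc(OC)c2c(OC)cccc12
A8 | alternative 3 | (2S)-5-(benzyloxy)-4-(4,5-dimethoxynaphthalen-1-yl)-2-methyl-2H-chromene | C[C@H]1C=C(c2ccc(OC)c3c(OC)cccc23)c2c(OCc3ccccc3)cccc2O1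
A9 | alternative 3 | 1-(benzyloxy)-3-[(2S)-but-3-en-2-yloxy]-2-[1-(4,5-dimethoxynaphthalen-1-yl)ethenyl]benzene | C[C@@H](C=C)Oc1cccc(OCc2ccccc2)c1C(=C)c1ccc(OC)c2c(OC)cccc12
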